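All runs were generated by integration with made-up constants; the scatter is artificial.

12.2% is the number behind the quick value requested: it is the target share, the percent of the consumed substrate that stands as target once a run has gone flat, read here as the mean of Monday's readings, with the substrate of that run, charged with 2.2 equiv of reagent, counted as consumed.

| flask | substrate | reagent | remark | time |
|---|---|---|---|---|
| Friday's | 0.21 M | 0.55 equiv | run made earlier |  |
| Monday's | 0.21 M | 2.2 equiv | run made earlier |  |
| Wednesday's | 0.42 M | 1.1 equiv | run made earlier |  |
| flask | 0.21 M | 1.10 equiv |  | 2.5 min |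

| run | time / min | target / % | intermediate C / % |
|---|---|---|---|
| Friday's | 0.167 | 10.5 | 1.7 |
| Friday's | 0.500 | 7.6 | 3.5 |
| Friday's | 0.833 | 6.2 | 3.7 |
| Friday's | 1.33 | 7.1 | 2.2 |
| Friday's | 2.00 | 7.1 | 3.1 |
| Friday's | 2.50 | 4.1 | 4.3 |
| Monday's | 0.417 | 11.9 | 3.7 |
| Monday's | 0.833 | 12.6 | 4.6 |
| Monday's | 1.33 | 13.8 | 3.9 |
| Monday's | 1.50 | 11.2 | 4.0 |
| Monday's | 2.00 | 11.9 | 2.8 |
| Monday's | 2.50 | 12.1 | 1.2 |
| Wednesday's | 0.200 | 14.9 | 4.6 |
| Wednesday's | 0.667 | 11.8 | 6.4 |
| Wednesday's | 1.33 | 10.9 | 5.0 |
| Wednesday's | 2.00 | 14.6 | 6.8 |
| Wednesday's | 2.50 | 10.3 | 5.2 |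

(each reading ± 1 percentage point)

- what was read earlier has a scatter of 1 percentage point, one standard deviation

- concentration of target at 2.5 min, in M
- concentration of intermediate C at 2.5 min, in M

Friday's run, short of reagent at 0.55 equiv and counted one reagent per substrate, gives a share of 11.7% from its readings after 0.167 min, and Wednesday's run gives 11.9% from its readings after 0.200 min. The new flask charges 1.10 equiv, so on that count substrate is the limiting reagent, and my reckoning takes its charge as consumed:

target = target share × substrate charged = 12.2% × 0.21 M = 0.0257 M

For intermediate C, my rough value comes from the last reading of Wednesday's run, which has the same equivalents but twice the substrate concentration: 5.2% of 0.21 M is 0.0109 M.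

The forecast differs from my reckoning: it gives 0.02 M of target and 0.0067 M of intermediate C, on the ground that “target yield seems to follow reagent concentration”. That ground and the target share both suit Monday's and Wednesday's runs, and they part on the new flask, which has Monday's substrate concentration and Wednesday's equivalents.

The flask gives 0.0255 M of target and 0.0107 M of intermediate C.

    reagent + intermediate A → intermediate B (k = 0.0890 /M/s)
    substrate + reagent → target (k = 3.10 /M/s)
    intermediate B → intermediate D (k = 0.00330 /s)
    substrate + reagent → intermediate A (k = 0.300 /M/s)
    intermediate A ⇌ intermediate C (K = 1.90, k = 0.0720 /s)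
    target ⇌ isomer of the product (K = 6.50, k = 0.300 /s)
    intermediate D → side product (k = 0.00180 /s)

At 2.5 min the flask holds 0% substrate and 12.2% target, against a target share of 12.2% read from Monday's run.

In the same flask with 0.280 equiv of reagent, where reagent is the limiting one on the same count, the target share applied to the substrate that reagent can consume gives 0.00717 M of target. That neighbouring flask gives 0.00715 M at 2.50 min, with 0% reagent and 72.0% substrate left.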